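The route is built on cutting both C–CH3 bonds at the quaternary ring-A carbon, C(CH3)2, which sits between the two enolised C–O carbons of the cyclohexadienone (ring A). In an aromatic acetylphloroglucinol this carbon is the lone C–H position. The precursor is therefore the fully aromatic diarylmethane in which a 3-acetyl-2,4,6-trihydroxyphenyl ring is joined by CH2 to C-6 of 8-acetyl-5,7-dihydroxy-2,2-dimethyl-2H-chromene (benzene ring B, pyran ring C). One operation, double C-methylation with iodomethane and methoxide, installs both methyls and dearomatises ring A to the β-triketone. The precursor is assembled from 2,4,6-trihydroxyacetophenone by chromene annulation, aminomethylation and quinone-methide benzylation.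

Key step: step 4

Remark: the target has no stereocentre and no stereogenic double bond, so it is a single achiral compound and no configuration has to be set; it is drawn as one enol tautomer of the ring-A β-triketone.

Step 1
Reactants: 1 2,4,6-trihydroxyacetophenone; 2 3-methylbut-2-enal
Product: 4 1-(5,7-dihydroxy-2,2-dimethyl-2H-chromen-8-yl)ethan-1-one, via oxatriene 3 (not isolated)
Conditions: 2 (1.0 equiv), 1 (1.3 equiv), EDDA (10 mol%), xylene, 130 °C; chromatography
Reagents that add atoms: 3-methylbut-2-enal, CC(C)=CC=O
Why: Amine-mediated Knoevenagel-type condensation of prenal (as its iminium ion) at ring carbon C-3 of 1 should give oxatriene 3, whose thermal oxa-6π electrocyclisation onto the oxygen ortho to the acetyl group forms the 2,2-dimethyl-2H-pyran ring (formal [3+3] chromene annulation); closure onto the para oxygen would give the 6-acetyl isomer, to be removed by chromatography, and the slight excess of 1 disfavours double annulation.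

Step 2
Reactants: 4 1-(5,7-dihydroxy-2,2-dimethyl-2H-chromen-8-yl)ethan-1-one; 5 bis(dimethylamino)methane
Product: 6 1-{6-[(dimethylamino)methyl]-5,7-dihydroxy-2,2-dimethyl-2H-chromen-8-yl}ethan-1-one
Conditions: CH2(NMe2)2 (1.3 equiv), 1,4-dioxane, rt
Reagents that add atoms: bis(dimethylamino)methane, CN(C)CN(C)C
Why: Phenolic Mannich aminomethylation, in which the acidic phenol protonates the aminal to release the N,N-dimethylmethyleneiminium ion and C-6 of 4, the only unsubstituted ring carbon and the one flanked by both hydroxyls, attacks it, so that one CH2 unit is placed without regiochemical ambiguity.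

Step 3
Reactants: 6 1-{6-[(dimethylamino)methyl]-5,7-dihydroxy-2,2-dimethyl-2H-chromen-8-yl}ethan-1-one; 1 2,4,6-trihydroxyacetophenone
Product: 8 1-{6-[(3-acetyl-2,4,6-trihydroxyphenyl)methyl]-5,7-dihydroxy-2,2-dimethyl-2H-chromen-8-yl}ethan-1-one, via quinone methide 7 (not isolated)
Conditions: 1 (3 equiv), 1,4-dioxane, 90 °C, N2 sweep
Reagents that add atoms: 2,4,6-trihydroxyacetophenone, CC(=O)c1c(O)cc(O)cc1O
Why: Thermal loss of dimethylamine from the zwitterionic Mannich base should give ortho-quinone methide 7, which is trapped by Michael addition of the nucleophilic C-3 of 1 followed by rearomatisation (Mannich-base/quinone-methide benzylation); the excess of 1 limits a second benzylation at its remaining free carbon, and the slow release of 7 in the absence of free 4 disfavours symmetric dimers.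

Step 4
Reactants: 8 1-{6-[(3-acetyl-2,4,6-trihydroxyphenyl)methyl]-5,7-dihydroxy-2,2-dimethyl-2H-chromen-8-yl}ethan-1-one; 9 iodomethane
Product: 11 2-acetyl-6-[(8-acetyl-5,7-dihydroxy-2,2-dimethyl-2H-chromen-6-yl)methyl]-3,5-dihydroxy-4,4-dimethylcyclohexa-2,5-dien-1-one (target), via monomethyl arene 10 (not isolated)
Conditions: NaOMe (4 equiv), MeI (2.2 equiv, slow addition), MeOH, 0 °C to rt; then 1 M HCl
Reagents that add atoms: iodomethane, CI
Why: In methanolic NaOMe ring A of 8 is a polyphenoxide whose only C–H carbon (C-5′, between the C-4′ and C-6′ oxygens) should attack MeI in an SN2 C-alkylation; proton loss re-forms the arene 10, and a second SN2 at the same, now methyl-bearing, carbon creates the C(CH3)2 centre and leaves ring A as the enolised β-triketone, whose stabilised enolate is a poor nucleophile. The closest known reaction type is the NaOMe/MeI gem-C-dimethylation of acylphloroglucinols to acylfilicinic acids (alkylative dearomatisation). No ring is formed and no stereocentre arises, because the new quaternary carbon carries two identical methyl groups. The step needs C- over O-alkylation (hydrogen-bonded, sodium-paired phenoxides in MeOH react at carbon), ring A over ring B (ring A holds the only unsubstituted carbon and is the more electron-rich trioxygenated anion, whereas ring B is fully substituted with one oxygen locked in the pyran ether), and the methylated carbon over the bridge-bearing carbons (CH3 is much smaller than the doubly ortho-substituted arylmethyl group). Limiting MeI to about 2.2 equiv, keeping the temperature at or below rt and quenching with acid should hold back a third methylation and base-induced exchange of the CH2 bridge.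

Compound list
1 | 2,4,6-trihydroxyacetophenone | CC(=O)c1c(O)cc(O)cc1O | starting material
2 | 3-methylbut-2-enal (prenal) | CC(C)=CC=O | starting material
3 | oxatriene, not isolated: (6Z)-2-acetyl-3,5-dihydroxy-6-(3-methylbut-2-en-1-ylidene)cyclohexa-2,4-dien-1-one | O=C1C(C(C)=O)=C(O)C=C(O)/C1=C/C=C(C)C | intermediate
4 | 1-(5,7-dihydroxy-2,2-dimethyl-2H-chromen-8-yl)ethan-1-one | CC(=O)c1c(O)cc(O)c2C=CC(C)(C)Oc12 | intermediate
5 | bis(dimethylamino)methane (N,N,N′,N′-tetramethylmethanediamine) | CN(C)CN(C)C | starting material
6 | 1-{6-[(dimethylamino)methyl]-5,7-dihydroxy-2,2-dimethyl-2H-chromen-8-yl}ethan-1-one | CC(=O)c1c(O)c(CN(C)C)c(O)c2C=CC(C)(C)Oc12 | intermediate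
7 | quinone methide, not isolated: 8-acetyl-7-hydroxy-2,2-dimethyl-6-methylidene-2H-chromen-5(6H)-one | C=C1C(=O)C2=C(OC(C)(C)C=C2)C(C(C)=O)=C1O | intermediate
8 | 1-{6-[(3-acetyl-2,4,6-trihydroxyphenyl)methyl]-5,7-dihydroxy-2,2-dimethyl-2H-chromen-8-yl}ethan-1-one | CC(=O)c1c(O)cc(O)c(Cc2c(O)c3c(c(C(C)=O)c2O)OC(C)(C)C=C3)c1O | intermediate
9 | iodomethane | CI | starting material
10 | monomethyl arene, not isolated: 1-{6-[(3-acetyl-2,4,6-trihydroxy-5-methylphenyl)methyl]-5,7-dihydroxy-2,2-dimethyl-2H-chromen-8-yl}ethan-1-one | CC(=O)c1c(O)c(C)c(O)c(Cc2c(O)c3c(c(C(C)=O)c2O)OC(C)(C)C=C3)c1O | intermediate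
11 | 2-acetyl-6-[(8-acetyl-5,7-dihydroxy-2,2-dimethyl-2H-chromen-6-yl)methyl]-3,5-dihydroxy-4,4-dimethylcyclohexa-2,5-dien-1-one | CC(=O)C1=C(O)C(C)(C)C(O)=C(Cc2c(O)c3c(c(C(C)=O)c2O)OC(C)(C)C=C3)C1=O | target

Total step count: 4
Longest linear sequence: 4 steps (1 → 4 → 6 → 8 → 11)

Steps most likely to fail

1. Step 4 (key step). Methylation may go to oxygen, to the bridge-bearing carbon of ring A or to C-6 of ring B, or a third methyl may be taken up; prolonged base may also redistribute the CH2 bridge between the rings. Fallback: the order of events is reversed. The fallback sets out from 1, which is gem-dimethylated first with NaOMe/MeI in MeOH to give 2-acetyl-3,5-dihydroxy-4,4-dimethylcyclohexa-2,5-dien-1-one F1. An excess of F1 is then heated with Mannich base 6 in dioxane so that quinone methide 7 is trapped by the single nucleophilic C–H of F1. This comes back to the route at target 11.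

2. Step 1. The pyran may close onto the oxygen para to the acetyl group instead of the ortho oxygen, and a second annulation may occur at the other free carbon. Fallback: the para hydroxyl is masked so that only ortho closure is possible. Setting out from 1, MOMCl (1 equiv) and iPr2NEt at 0 °C should give 1-[2,6-dihydroxy-4-(methoxymethoxy)phenyl]ethan-1-one F2. The same EDDA/prenal annulation then leads to 1-[7-hydroxy-5-(methoxymethoxy)-2,2-dimethyl-2H-chromen-8-yl]ethan-1-one F3. HCl in MeOH removes the acetal and the fallback returns to the route at 4.

3. Step 3. The ring-A partner may be benzylated twice, the quinone methide may condense with itself, or heat and amine may exchange the methylene bridge to give symmetric dimers. Fallback: the bridge is made first by a homo-coupling that needs no cross-selectivity. Setting out from 1, aqueous formaldehyde (0.4 equiv) in dilute acid should give 1,1′-[methylenebis(2,4,6-trihydroxy-3,1-phenylene)]di(ethan-1-one) F4. One EDDA/prenal annulation with sub-stoichiometric 2, with recovery of unreacted F4, then desymmetrises the dimer and returns to the route at 8.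

Further compounds
F1 | step 4 | 2-acetyl-3,5-dihydroxy-4,4-dimethylcyclohexa-2,5-dien-1-one (acetylfilicinic acid) | CC(=O)C1=C(O)C(C)(C)C(O)=CC1=O
F2 | step 1 | 1-[2,6-dihydroxy-4-(methoxymethoxy)phenyl]ethan-1-one | CC(=O)c1c(O)cc(OCOC)cc1O
F3 | step 1 | 1-[7-hydroxy-5-(methoxymethoxy)-2,2-dimethyl-2H-chromen-8-yl]ethan-1-one | CC(=O)c1c(O)cc(OCOC)c2C=CC(C)(C)Oc12
F4 | step 3 | 1,1′-[methylenebis(2,4,6-trihydroxy-3,1-phenylene)]di(ethan-1-one) | CC(=O)c1c(O)cc(O)c(Cc2c(O)cc(O)c(C(C)=O)c2O)c1O
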